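## Retrosynthetic overview
1. C8–O ester bond: the target gives the 8-hydroxy lactone and (Z)-2-(acetoxymethyl)but-2-enoic acid, which comes from crotonaldehyde.
2. Key disconnection C6–C7 (with the O6–C12 lactone bond): the ten-membered ring is closed last. C7 of a 2-(acetoxymethyl)acrylate is turned from acceptor into donor (π-allylpalladium to allylindium, a β-acyl carbanion or homoenolate equivalent) and added to the C6 aldehyde.
3. The C6 aldehyde, the Z-C4=C5 alkene and the C3 hemiketal all come from one oxidative opening of a 2-(Z-alkenyl)-3-methylfuran, captured by the C10 hydroxyl.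
4. C7–C8 comes from Ni/Cr coupling of a β-bromoacrylate linchpin with a β-hydroxy aldehyde. C2–C3 comes from Sonogashira coupling and semi-hydrogenation. C10 comes from Sharpless epoxidation of a C6 enynol.
5. Ring order: 2,5-dihydrofuran hemiketal first, ten-membered carbocycle second, γ-lactone third.

Assumption: germacrane numbering (C1–C15) is used for atom labels; 1, 4, 9 and 18 are taken as catalogue chemicals; hemiketal 14 equilibrates at C3 (through the open keto form and a spiro-lactol) and is drawn as the epimer that can cyclise.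

## Route

Step 1
Reactants: 1 (E)-3-methylpent-2-en-4-yn-1-ol
Product: 2 [(2S,3S)-3-ethynyl-3-methyloxiran-2-yl]methanol
Conditions: Ti(OiPr)4 (10 mol %), L-(+)-diethyl tartrate (12 mol %), t-BuOOH (2 equiv), 4 Å molecular sieves, CH2Cl2, −20 °C
Reagents that add atoms: tert-butyl hydroperoxide CC(C)(C)OO
Why: Katsuki–Sharpless asymmetric epoxidation of an E-trisubstituted allylic alcohol, in which the L-(+)-tartrate catalyst delivers oxygen (as with geraniol) to the face giving the (2S,3S)-epoxide and so fixes the future C10–O bond, while the alkyne is inert.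

Step 2
Reactants: 2 [(2S,3S)-3-ethynyl-3-methyloxiran-2-yl]methanol
Product: 3 (R)-3-methylpent-4-yne-1,3-diol
Conditions: NaAlH2(OCH2CH2OMe)2 (1.5 equiv), THF, −20 → 0 °C; aq. potassium sodium tartrate
Reagents that add atoms: none
Why: Hydroxyl-directed hydride opening of a 2,3-epoxy alcohol, in which the alkoxyaluminate delivers hydride to the carbinol-side carbon (future C9), the tertiary C–O bond is untouched so C10 is retained (the descriptor becomes R through priorities only), and at or below 0 °C the terminal alkyne is not hydroaluminated.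

Step 3
Reactants: 4 3-methylfuran
Product: 5 2-bromo-3-methylfuran
Conditions: NBS (1.0 equiv), DMF, 0 °C, dark; used directly
Reagents that add atoms: N-bromosuccinimide O=C1CCC(=O)N1Br
Why: Electrophilic aromatic bromination at the α-position next to the methyl group, the most activated site of the ring, with no stereocentre involved.

Step 4
Reactants: 3 (R)-3-methylpent-4-yne-1,3-diol; 5 2-bromo-3-methylfuran
Product: 6 (R)-3-methyl-5-(3-methylfuran-2-yl)pent-4-yne-1,3-diol
Conditions: PdCl2(PPh3)2 (3 mol %), CuI (6 mol %), Et3N–THF, 45 °C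
Reagents that add atoms: none
Why: Sonogashira coupling forms C2–C3, tolerates the free diol and does not touch C10.

Step 5
Reactants: 6 (R)-3-methyl-5-(3-methylfuran-2-yl)pent-4-yne-1,3-diol
Product: 7 (3R,4Z)-3-methyl-5-(3-methylfuran-2-yl)pent-4-ene-1,3-diol
Conditions: H2 (1 atm), Pd/CaCO3 poisoned with Pb(OAc)2 (5 wt %), quinoline, EtOAc, rt
Reagents that add atoms: none
Why: Lindlar-type syn semi-hydrogenation sets the Z C1=C2 alkene that later lets O10 reach C3, and the furan is not reduced.

Step 6
Reactants: 7 (3R,4Z)-3-methyl-5-(3-methylfuran-2-yl)pent-4-ene-1,3-diol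
Product: 8 (3R,4Z)-3-hydroxy-3-methyl-5-(3-methylfuran-2-yl)pent-4-enal
Conditions: Dess–Martin periodinane (1.2 equiv), NaHCO3, CH2Cl2, 0 °C
Reagents that add atoms: none
Why: Dess–Martin oxidation can only act on the primary alcohol (the other is tertiary), and the buffered neutral medium spares the acid-labile furyl allylic alcohol and avoids retro-aldol cleavage.

Step 7
Reactants: 9 methyl 2-(bromomethyl)acrylate
Product: 11 methyl (Z)-3-bromo-2-(bromomethyl)acrylate, via tribromo ester 10 (not isolated)
Conditions: Br2 (1.0 equiv), CH2Cl2, rt; then i-Pr2NEt (1.05 equiv), 0 °C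
Reagents that add atoms: bromine BrBr
Why: Bromine addition followed by E2 dehydrobromination, where the two CH2Br groups of 10 are equivalent so only one regioisomer can form, and by analogy with the 3-bromomethacrylates the vinylic bromine ends up trans to the ester.

Step 8
Reactants: 11 methyl (Z)-3-bromo-2-(bromomethyl)acrylate
Product: 12 methyl (E)-2-(acetoxymethyl)-3-bromoacrylate
Conditions: KOAc (1.2 equiv), DMF, 0 °C → rt
Reagents that add atoms: potassium acetate CC(=O)[O-].[K+]
Why: SN2 displacement of the allylic bromide by acetate, in which the vinylic bromide is inert and the geometry is kept (the descriptor becomes E through priorities only).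

Step 9
Reactants: 8 (3R,4Z)-3-hydroxy-3-methyl-5-(3-methylfuran-2-yl)pent-4-enal; 12 methyl (E)-2-(acetoxymethyl)-3-bromoacrylate
Product: 13 methyl (2E,4R,6R,7Z)-2-(acetoxymethyl)-6-hydroxy-6-methyl-8-(3-methylfuran-2-yl)-4-(triethylsilyloxy)octa-2,7-dienoate
Conditions: CrCl2 (10 mol %), valinol-derived oxazoline–sulfonamide ligand (12 mol %, the antipode that directs Si-face attack), NiCl2·(2,9-dimethyl-1,10-phenanthroline) (2 mol %), Mn (2 equiv), LiCl (2 equiv), Et3SiCl (1.5 equiv), MeCN, rt
Reagents that add atoms: chlorotriethylsilane CC[Si](Cl)(CC)CC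
Why: Catalytic asymmetric Nozaki–Hiyama–Kishi coupling, in which zerovalent nickel inserts into the activated vinylic C–Br bond with retention, the ligand-bound trivalent alkenylchromium adds to the Si face of the aldehyde to set 8R, and Et3SiCl releases the chromium alkoxide directly as the TES ether (the tertiary OH is not silylated without base, and C8 trans to the ester cannot lactonise).

Step 10
Reactants: 13 methyl (2E,4R,6R,7Z)-2-(acetoxymethyl)-6-hydroxy-6-methyl-8-(3-methylfuran-2-yl)-4-(triethylsilyloxy)octa-2,7-dienoate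
Product: 14 methyl (2E,4R)-2-(acetoxymethyl)-5-{(2R,5R)-5-hydroxy-2-methyl-5-[(Z)-4-oxobut-2-en-2-yl]-2,5-dihydrofuran-2-yl}-4-(triethylsilyloxy)pent-2-enoate
Conditions: NBS (1.05 equiv), NaHCO3 (2 equiv), acetone–H2O 10:1, −20 °C
Reagents that add atoms: water O
Why: Oxidative furan ring opening (bromonium attack at the free α-carbon C6, capture of the C3 oxocarbenium ion by the cis-placed C10 hydroxyl, hydrolysis of the α-bromo ether) transfers the cyclic geometry of the furan into the Z C4=C5 enal and builds the dihydrofuran hemiketal, while the electron-poor acrylate is untouched and C3 stays equilibrating.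

Step 11
Reactants: 14 methyl (2E,4R)-2-(acetoxymethyl)-5-{(2R,5R)-5-hydroxy-2-methyl-5-[(Z)-4-oxobut-2-en-2-yl]-2,5-dihydrofuran-2-yl}-4-(triethylsilyloxy)pent-2-enoate
Product: 17 (1Z,4Z,3R,6R,7R,8R,10R)-3,8-dihydroxy-3,10-epoxygermacra-1,4,11(13)-trien-12,6-olide, via allylindium species 15 (not isolated), via macrocyclic hydroxy ester 16 (not isolated)
Conditions: Pd(PPh3)4 (10 mol %), InI (2.5 equiv), THF, rt, 14 added over 10 h (final 2 mM); aq. HCl quench; p-TsOH (0.2 equiv), CH2Cl2, rt; then 1 M HCl–THF, rt
Reagents that add atoms: none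
Why: Proposed new method: zerovalent palladium ionises the allylic acetate to a 2-(methoxycarbonyl)-π-allyl complex that monovalent indium reduces to allylindium 15, so that C7 (the β-carbon of an acrylate, by nature an acceptor) becomes a homoenolate-type donor and attacks the equally electrophilic aldehyde carbon C6, the closest known reaction types being the palladium/indium umpolung allylation of aldehydes with allylic acetates and the Barbier/Nozaki–Hiyama ten-ring closures of 2-(halomethyl)acrylates used for germacranolides; the cis-2,5-dihydrofuran holds both arms on one face, the C8–O bond lies in the allyl plane next to indium (inside-alkoxy arrangement) so the C9 tether brings the aldehyde to the C7 face that gives 7R, the chair with C5 and C8 antiperiplanar gives the 6,7-anti adduct (6R, hence the trans-lactone), only the C3 epimer with cis arms can close so 3R is fixed, and acid lactonises the only free hydroxyl (O6) before the silyl ether is cleaved.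

Step 12
Reactants: 18 (E)-but-2-enal (crotonaldehyde)
Product: 19 (Z)-2-iodobut-2-enal
Conditions: I2 (1.2 equiv), K2CO3 (1.2 equiv), DMAP (0.2 equiv), THF–H2O 1:1, rt
Reagents that add atoms: iodine [I][I]
Why: Baylis–Hillman-type α-iodination (DMAP conjugate addition, enolate iodination, E1cB loss of DMAP) gives the Z-iodoenal in which CH3 stays trans to CHO and therefore cis to iodine.

Step 13
Reactants: 19 (Z)-2-iodobut-2-enal
Product: 20 (Z)-2-iodobut-2-en-1-ol
Conditions: NaBH4 (0.3 equiv), MeOH, 0 °C
Reagents that add atoms: none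
Why: Simple 1,2-reduction of the aldehyde leaves the alkene geometry and the C–I bond unchanged.

Step 14
Reactants: 20 (Z)-2-iodobut-2-en-1-ol
Product: 23 (Z)-2-(acetoxymethyl)but-2-enoic acid, via dilithio alkoxide 21 (not isolated), via dilithium carboxylate 22 (not isolated)
Conditions: n-BuLi (2.1 equiv), Et2O, −78 °C; CO2, −78 → 0 °C, argon purge; Ac2O (1.2 equiv), 0 °C; 1 M HCl
Reagents that add atoms: carbon dioxide O=C=O; acetic anhydride CC(=O)OC(C)=O
Why: Iodine–lithium exchange and carboxylation proceed with retention so CO2H ends up cis to CH3 (angelate-type Z geometry), and the alkoxide, far more nucleophilic than the carboxylate, is the site acetylated before acidic work-up.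

Step 15
Reactants: 17 (1Z,4Z,3R,6R,7R,8R,10R)-3,8-dihydroxy-3,10-epoxygermacra-1,4,11(13)-trien-12,6-olide; 23 (Z)-2-(acetoxymethyl)but-2-enoic acid
Product: 25 target CNP0256971.1, via mixed anhydride 24 (not isolated)
Conditions: 23, 2,4,6-Cl3C6H2COCl, Et3N, toluene, rt; then 17, DMAP (1 equiv), 0 °C → rt
Reagents that add atoms: none
Why: Yamaguchi esterification acylates only the secondary C8 hydroxyl (C3–OH is a tertiary hemiketal) without breaking the C8–O bond, so 8R is retained, and the low temperature limits Z to E isomerisation of the angelate-type acyl group.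

## Compound list
1 | (E)-3-methylpent-2-en-4-yn-1-ol | C#C/C(C)=C/CO | starting material
2 | [(2S,3S)-3-ethynyl-3-methyloxiran-2-yl]methanol | OC[C@@H]1O[C@@]1(C)C#C | intermediate
3 | (R)-3-methylpent-4-yne-1,3-diol | OCC[C@@](C)(O)C#C | intermediate
4 | 3-methylfuran | Cc1ccoc1 | starting material
5 | 2-bromo-3-methylfuran | Cc1ccoc1Br | intermediate
6 | (R)-3-methyl-5-(3-methylfuran-2-yl)pent-4-yne-1,3-diol | OCC[C@@](C)(O)C#Cc1occc1C | intermediate
7 | (3R,4Z)-3-methyl-5-(3-methylfuran-2-yl)pent-4-ene-1,3-diol | OCC[C@@](C)(O)/C=C\c1occc1C | intermediate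
8 | (3R,4Z)-3-hydroxy-3-methyl-5-(3-methylfuran-2-yl)pent-4-enal | O=CC[C@@](C)(O)/C=C\c1occc1C | intermediate
9 | methyl 2-(bromomethyl)acrylate | C=C(CBr)C(=O)OC | starting material
10 | methyl 2,3-dibromo-2-(bromomethyl)propanoate | COC(=O)C(Br)(CBr)CBr | intermediate
11 | methyl (Z)-3-bromo-2-(bromomethyl)acrylate (Br trans to ester) | COC(=O)/C(CBr)=C/Br | intermediate
12 | methyl (E)-2-(acetoxymethyl)-3-bromoacrylate (Br trans to ester) | COC(=O)/C(COC(C)=O)=C/Br | intermediate
13 | methyl (2E,4R,6R,7Z)-2-(acetoxymethyl)-6-hydroxy-6-methyl-8-(3-methylfuran-2-yl)-4-(triethylsilyloxy)octa-2,7-dienoate | COC(=O)/C(COC(C)=O)=C/[C@H](O[Si](CC)(CC)CC)C[C@@](C)(O)/C=C\c1occc1C | intermediate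
14 | hemiketal Z-enal: methyl (2E,4R)-2-(acetoxymethyl)-5-{(2R,5R)-5-hydroxy-2-methyl-5-[(Z)-4-oxobut-2-en-2-yl]-2,5-dihydrofuran-2-yl}-4-(triethylsilyloxy)pent-2-enoate | COC(=O)/C(COC(C)=O)=C/[C@H](O[Si](CC)(CC)CC)C[C@]1(C)C=C[C@@](O)(O1)/C(C)=C\C=O | intermediate
15 | acetoxy(iodo)allylindium from 14 (trivalent indium on C13, otherwise as 14) | COC(=O)/C(C[In]([I])OC(C)=O)=C/[C@H](O[Si](CC)(CC)CC)C[C@]1(C)C=C[C@@](O)(O1)/C(C)=C\C=O | intermediate
16 | methyl 2-[(1R,2Z,4R,5S,6R,8R)-1,4-dihydroxy-2,8-dimethyl-6-(triethylsilyloxy)-11-oxabicyclo[6.2.1]undeca-2,9-dien-5-yl]acrylate (spatially as the target at C3, C6, C7, C8, C10) | C=C(C(=O)OC)[C@H]1[C@H](O)/C=C(/C)[C@@]2(O)C=C[C@@](C)(C[C@H]1O[Si](CC)(CC)CC)O2 | intermediate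
17 | (1Z,4Z,3R,6R,7R,8R,10R)-3,8-dihydroxy-3,10-epoxygermacra-1,4,11(13)-trien-12,6-olide | C=C1C(=O)O[C@@H]2/C=C(/C)[C@@]3(O)C=C[C@@](C)(C[C@@H](O)[C@@H]12)O3 | intermediate
18 | (E)-but-2-enal | C/C=C/C=O | starting material
19 | (Z)-2-iodobut-2-enal | C/C=C(\I)C=O | intermediate
20 | (Z)-2-iodobut-2-en-1-ol | C/C=C(\I)CO | intermediate
21 | lithium (E)-2-lithiobut-2-en-1-olate | C/C=C(\[Li])CO[Li] | intermediate
22 | dilithium (Z)-2-(oxidomethyl)but-2-enoate | C/C=C(\C(=O)O[Li])CO[Li] | intermediate
23 | (Z)-2-(acetoxymethyl)but-2-enoic acid | C/C=C(\C(O)=O)COC(C)=O | intermediate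
24 | (Z)-2-(acetoxymethyl)but-2-enoic 2,4,6-trichlorobenzoic anhydride | C/C=C(\C(=O)OC(=O)c1c(Cl)cc(Cl)cc1Cl)COC(C)=O | intermediate
25 | CNP0256971.1: (1Z,4Z,3R,6R,7R,8R,10R)-8-[(Z)-2-(acetoxymethyl)but-2-enoyloxy]-3-hydroxy-3,10-epoxygermacra-1,4,11(13)-trien-12,6-olide | C=C1C(=O)O[C@@H]2/C=C(/C)[C@@]3(O)C=C[C@@](C)(C[C@@H](OC(=O)/C(=C\C)COC(C)=O)[C@@H]12)O3 | target

## Step count
- **Total step count:** 15 (one-pot sequences counted once).
- **Longest linear sequence:** 9 steps (1, 2, 4, 5, 6, 9, 10, 11, 15).

## Steps most likely to fail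

**Step 11 (ring closure and the C6/C7 configuration).** The fallback sets out from 8 and comes back at 17. It replaces the in-flask polarity inversion with a preformed allylboronate of fixed geometry. Aldehyde 8 is alkynylated with methyl propiolate (Me2Zn, ProPhenol ligand) to the (R)-γ-hydroxy ynoate F1. Silylation (Et3SiCl, imidazole) gives the TES ether F2. Conjugate syn-hydroalumination (i-Bu2AlH, HMPA), followed by trapping of the α-alumino acrylate with ICH2B(pin), gives the allylboronate F3, in which C8 is cis to the ester. NBS oxidation as in step 10 unmasks the boronate aldehyde F4. F4 closes the ring on heating (toluene, 80 °C, 2 mM) through a closed chair in which the E-crotyl-type geometry gives the 6,7-anti adduct. No free organometal is present that could eliminate or be protonated. The acid treatment of step 11 then gives 17.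

**Step 9 (facial control and in-flask silylation).** The fallback sets out from 8 and 12 and comes back at 13. C8 is set by substrate-directed reduction instead of during the C–C bond formation. Ligand-free coupling (CrCl2 4 equiv, NiCl2 1 mol %, DMF) gives the allylic alcohol F5 as a C8 epimer mixture. Dess–Martin oxidation gives the β-hydroxy enone F6. Me4NBH(OAc)3 (MeCN–AcOH, −30 °C), bound to the tertiary C10 hydroxyl, delivers hydride intramolecularly (Evans–Saksena 1,3-anti reduction) to give the (8R)-diol F7. Selective silylation of the secondary hydroxyl (Et3SiCl, imidazole, 0 °C) returns 13.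

**Step 10 (chemoselective opening of a vinylfuran next to a labile tertiary allylic alcohol).** The fallback sets out from 13 and comes back at 14. Oxidation and hydrolysis are separated. NBS in MeOH with NaHCO3 at −40 °C (or anodic methoxylation) gives the isolable spiro-acetal F8, with O10 on C3 and OMe on C6, as acetal epimers. F8 can be purified. It is then opened with pyridinium p-toluenesulfonate in acetone–H2O to 14.

## Further compounds
F1 | step 11 | methyl (4R,6R,7Z)-4,6-dihydroxy-6-methyl-8-(3-methylfuran-2-yl)oct-7-en-2-ynoate | COC(=O)C#C[C@H](O)C[C@@](C)(O)/C=C\c1occc1C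
F2 | step 11 | methyl (4R,6R,7Z)-6-hydroxy-6-methyl-8-(3-methylfuran-2-yl)-4-(triethylsilyloxy)oct-7-en-2-ynoate | COC(=O)C#C[C@H](O[Si](CC)(CC)CC)C[C@@](C)(O)/C=C\c1occc1C
F3 | step 11 | methyl (2Z,4R,6R,7Z)-6-hydroxy-6-methyl-8-(3-methylfuran-2-yl)-2-[(4,4,5,5-tetramethyl-1,3,2-dioxaborolan-2-yl)methyl]-4-(triethylsilyloxy)octa-2,7-dienoate | COC(=O)/C(CB1OC(C)(C)C(C)(C)O1)=C\[C@H](O[Si](CC)(CC)CC)C[C@@](C)(O)/C=C\c1occc1C
F4 | step 11 | hemiketal Z-enal corresponding to 14 with CH2B(pin) in place of CH2OAc and C8 cis to the ester | COC(=O)/C(CB1OC(C)(C)C(C)(C)O1)=C\[C@H](O[Si](CC)(CC)CC)C[C@]1(C)C=C[C@@](O)(O1)/C(C)=C\C=O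
F5 | step 9 | methyl (2E,6R,7Z)-2-(acetoxymethyl)-4,6-dihydroxy-6-methyl-8-(3-methylfuran-2-yl)octa-2,7-dienoate (C4 epimers) | COC(=O)/C(COC(C)=O)=C/C(O)C[C@@](C)(O)/C=C\c1occc1C
F6 | step 9 | methyl (2E,6R,7Z)-2-(acetoxymethyl)-6-hydroxy-6-methyl-8-(3-methylfuran-2-yl)-4-oxoocta-2,7-dienoate | COC(=O)/C(COC(C)=O)=C/C(=O)C[C@@](C)(O)/C=C\c1occc1C
F7 | step 9 | methyl (2E,4R,6R,7Z)-2-(acetoxymethyl)-4,6-dihydroxy-6-methyl-8-(3-methylfuran-2-yl)octa-2,7-dienoate | COC(=O)/C(COC(C)=O)=C/[C@H](O)C[C@@](C)(O)/C=C\c1occc1C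
F8 | step 10 | 1,6-dioxaspiro[4.4]nona-3,8-diene methyl acetal of 14 (O10 on C3, OMe on C6, epimers at C3 and C6) | COC(=O)/C(COC(C)=O)=C/[C@H](O[Si](CC)(CC)CC)C[C@]1(C)C=CC2(O1)OC(OC)C=C2C
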